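**Retrosynthetic overview**
1. Target ⇐ desilylation and Z-selective ring-closing metathesis at C1=C10 of an acyclic diene; the ten-membered ring is closed last.
2. C8 ester ⇐ hydroxy α-methylene-γ-lactone + silyl-protected (E)-4-hydroxytiglic acid (from a Wittig reaction).
3. γ-Lactone (C7–C11 bond, C7 stereocentre, free 8-OH) ⇐ intramolecular opening of a trans-7,8-oxirane by a phosphonoacetate tethered on O6, then Horner–Wadsworth–Emmons methylenation (new step).
4. Bis-epoxy carbinol ⇐ cis-epoxy aldehyde + (E)-alkenylzinc (C6–C7 bond), then hydroxyl-directed Sharpless epoxidation.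
5. First ring and first stereocentres ⇐ Shi organocatalytic epoxidation of (Z)-3-methylhepta-2,6-dien-1-ol (prenol dianion + allyl bromide). Ring order: 4,5-oxirane → transient 7,8-oxirane → γ-lactone → cyclodecene.

Assumption: the SMILES is taken literally (germacrane numbering for atom labels): Z C1=C10 ring olefin, cis-4,5-epoxide, centres 4R,5S,6S,7R,8R, E side-chain olefin.

**Route**

Step 1
Reactants: 1 ethynylmagnesium bromide; 2 methallyl chloride (3-chloro-2-methylprop-1-ene)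
Product: 3 2-methylpent-1-en-4-yne
Conditions: CuCl (5 mol%), THF, 45 °C
Reagents that add atoms: none
Why: Copper-catalysed coupling of the alkynyl Grignard reagent with the allylic chloride (allylic substitution) gives the skipped enyne, and no stereocentre is formed.

Step 2
Reactants: 4 prenol (3-methylbut-2-en-1-ol); 5 allyl bromide
Product: 7 (2Z)-3-methylhepta-2,6-dien-1-ol, via dilithiated prenol 6 (not isolated)
Conditions: n-BuLi (2.2 equiv), TMEDA, Et2O/hexane, 0 → 23 °C; then 5, −78 → 23 °C; H2O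
Reagents that add atoms: none
Why: Alkoxide-directed allylic lithiation removes a proton from the methyl group cis to CH2OLi, and SN2 alkylation of this chelated dianion by allyl bromide (dianion alkylation) gives the Z-trisubstituted olefin, whose geometry is fixed by the O–Li–C chelate.

Step 3
Reactants: 7 (2Z)-3-methylhepta-2,6-dien-1-ol
Product: 8 [(2S,3R)-3-(but-3-en-1-yl)-3-methyloxiran-2-yl]methanol
Conditions: ent-Shi ketone (L-fructose-derived, 30 mol%), KHSO5 (as 2KHSO5·KHSO4·K2SO4), K2CO3, Bu4NHSO4, MeCN/CH2(OMe)2–aq. Na2B4O7 buffer (pH 10.5), 0 °C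
Reagents that add atoms: potassium peroxymonosulfate, [K+].[O-]S(=O)(=O)OO
Why: Shi asymmetric epoxidation, in which the chiral dioxirane attacks only the electron-rich trisubstituted olefin through the spiro transition state and the ent-ketone delivers oxygen to the face that gives the (2S,3R) cis-epoxide, so C4 (R) and C5 (S) are set as the first stereocentres.

Step 4
Reactants: 8 [(2S,3R)-3-(but-3-en-1-yl)-3-methyloxiran-2-yl]methanol
Product: 9 (2R,3R)-3-(but-3-en-1-yl)-3-methyloxirane-2-carbaldehyde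
Conditions: TEMPO (10 mol%), PhI(OAc)2, CH2Cl2, 23 °C
Reagents that add atoms: none
Why: TEMPO/PhI(OAc)2 oxidation (oxoammonium alcohol oxidation) stops at the aldehyde under neutral conditions, so the oxirane and its α-stereocentre are untouched (the descriptor at C2 changes by priority only).

Step 5
Reactants: 3 2-methylpent-1-en-4-yne; 9 (2R,3R)-3-(but-3-en-1-yl)-3-methyloxirane-2-carbaldehyde
Product: 12 (1S,2E)-1-[(2S,3R)-3-(but-3-en-1-yl)-3-methyloxiran-2-yl]-5-methylhexa-2,5-dien-1-ol, via alkenylzirconocene chloride 10 (not isolated), via alkenyl(methyl)zinc 11 (not isolated)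
Conditions: 3, Cp2Zr(H)Cl, CH2Cl2, 23 °C; Me2Zn, toluene, −65 °C; then 9, 0 °C; H2O
Reagents that add atoms: none
Why: Syn hydrozirconation of the alkyne fixes the E olefin, and after Zr-to-Zn transmetalation the alkenylzinc adds to the aldehyde (Wipf alkenylzinc addition) in the Felkin–Anh/Cornforth sense anti to the oxirane C–O bond, which sets C6 (S, erythro to the epoxide).

Step 6
Reactants: 12 (1S,2E)-1-[(2S,3R)-3-(but-3-en-1-yl)-3-methyloxiran-2-yl]-5-methylhexa-2,5-dien-1-ol
Product: 13 (S)-[(2S,3R)-3-(but-3-en-1-yl)-3-methyloxiran-2-yl][(2R,3R)-3-(2-methylprop-2-en-1-yl)oxiran-2-yl]methanol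
Conditions: Ti(OiPr)4 (20 mol%), D-(−)-diisopropyl tartrate (24 mol%), t-BuOOH, 4 Å MS, CH2Cl2, −20 °C
Reagents that add atoms: tert-butyl hydroperoxide, CC(C)(C)OO
Why: Katsuki–Sharpless epoxidation of the secondary allylic alcohol in its matched (fast, erythro-selective) pairing with D-(−)-tartrate touches only the allylic olefin and places the new oxirane oxygen on the face that makes C7 and C8 both R.

Step 7
Reactants: 13 (S)-[(2S,3R)-3-(but-3-en-1-yl)-3-methyloxiran-2-yl][(2R,3R)-3-(2-methylprop-2-en-1-yl)oxiran-2-yl]methanol; 14 2-(diethoxyphosphoryl)acetic acid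
Product: 15 (S)-[(2S,3R)-3-(but-3-en-1-yl)-3-methyloxiran-2-yl][(2S,3R)-3-(2-methylprop-2-en-1-yl)oxiran-2-yl]methyl 2-(diethoxyphosphoryl)acetate
Conditions: DCC, DMAP (10 mol%), CH2Cl2, 0 → 23 °C
Reagents that add atoms: none
Why: Steglich esterification acylates the secondary carbinol under neutral conditions without touching the two oxiranes, and no stereocentre changes (one oxirane descriptor changes by priority only).

Step 8
Reactants: 15 (S)-[(2S,3R)-3-(but-3-en-1-yl)-3-methyloxiran-2-yl][(2S,3R)-3-(2-methylprop-2-en-1-yl)oxiran-2-yl]methyl 2-(diethoxyphosphoryl)acetate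
Product: 17 (4R,5S)-5-[(2S,3R)-3-(but-3-en-1-yl)-3-methyloxiran-2-yl]-4-[(1R)-1-hydroxy-3-methylbut-3-en-1-yl]-3-methylideneoxolan-2-one, via phosphono lactone 16 (not isolated)
Conditions: NaH (1.05 equiv), THF, 0 → 50 °C; then (CH2O)n, 23 °C
Reagents that add atoms: formaldehyde (as paraformaldehyde), C=O
Why: Proposed new method: the sodium enolate of the phosphonoacetate tethered on O6 attacks the proximal oxirane carbon C7 in a 5-exo SN2 opening anti to the C7–O bond, so inversion sets C7 (R) and the trans-lactone while the oxirane oxygen stays on C8 as the free 8-OH (R); proton transfer from the acidic α-phosphono lactone then quenches the alkoxide (which suppresses translactonisation), and the resulting phosphonate anion is methylenated in the same pot by Horner–Wadsworth–Emmons reaction with formaldehyde; attack at C7 of the disubstituted oxirane should beat attack at C5 (next to the fully substituted C4) and 6-endo attack at C8; the closest known reactions are the intermolecular opening of epoxides by phosphonoacetate anions to α-phosphono-γ-lactones, the intramolecular C2 opening of 2,3-epoxy alcohol carbamates, and the methylenation of α-phosphono lactones.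

Step 9
Reactants: 18 2-[(tert-butyldimethylsilyl)oxy]acetaldehyde; 19 ethyl 2-(triphenyl-λ5-phosphanylidene)propanoate
Product: 20 ethyl (2E)-4-[(tert-butyldimethylsilyl)oxy]-2-methylbut-2-enoate
Conditions: CH2Cl2, 23 °C
Reagents that add atoms: none
Why: Wittig olefination with the stabilised ylide gives the E-trisubstituted enoate.

Step 10
Reactants: 20 ethyl (2E)-4-[(tert-butyldimethylsilyl)oxy]-2-methylbut-2-enoate
Product: 21 (2E)-4-[(tert-butyldimethylsilyl)oxy]-2-methylbut-2-enoic acid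
Conditions: LiOH, THF/H2O, 23 °C; then 1 M HCl to pH 4, 0 °C
Reagents that add atoms: lithium hydroxide, [Li+].[OH-]
Why: Saponification of the ethyl ester followed by mild acidification frees the acid while the primary silyl ether and the olefin geometry survive.

Step 11
Reactants: 17 (4R,5S)-5-[(2S,3R)-3-(but-3-en-1-yl)-3-methyloxiran-2-yl]-4-[(1R)-1-hydroxy-3-methylbut-3-en-1-yl]-3-methylideneoxolan-2-one; 21 (2E)-4-[(tert-butyldimethylsilyl)oxy]-2-methylbut-2-enoic acid
Product: 22 (1R)-1-[(2S,3R)-2-[(2S,3R)-3-(but-3-en-1-yl)-3-methyloxiran-2-yl]-4-methylidene-5-oxooxolan-3-yl]-3-methylbut-3-en-1-yl (2E)-4-[(tert-butyldimethylsilyl)oxy]-2-methylbut-2-enoate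
Conditions: DCC, DMAP (20 mol%), CH2Cl2, 23 °C
Reagents that add atoms: none
Why: Steglich esterification of the free 8-OH with the unsaturated acid leaves the lactone, the epoxide and every stereocentre untouched.

Step 12
Reactants: 22 (1R)-1-[(2S,3R)-2-[(2S,3R)-3-(but-3-en-1-yl)-3-methyloxiran-2-yl]-4-methylidene-5-oxooxolan-3-yl]-3-methylbut-3-en-1-yl (2E)-4-[(tert-butyldimethylsilyl)oxy]-2-methylbut-2-enoate
Product: 23 (1aR,4Z,7R,7aR,10aS,10bS)-1a,5-dimethyl-8-methylidene-9-oxo-1a,2,3,6,7,7a,8,9,10a,10b-decahydrooxireno[9,10]cyclodeca[1,2-b]furan-7-yl (2E)-4-[(tert-butyldimethylsilyl)oxy]-2-methylbut-2-enoate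
Conditions: second-generation Hoveyda–Grubbs catalyst (15 mol%), toluene (1 mM), 100 °C, argon sparge
Reagents that add atoms: none
Why: Ring-closing metathesis between the terminal vinyl group and the 1,1-disubstituted olefin closes the ten-membered ring with loss of ethene, the Z olefin being the geometry expected for a trisubstituted olefin formed in this medium ring, while the electron-poor methylene lactone and enoate olefins stay out.

Step 13
Reactants: 23 (1aR,4Z,7R,7aR,10aS,10bS)-1a,5-dimethyl-8-methylidene-9-oxo-1a,2,3,6,7,7a,8,9,10a,10b-decahydrooxireno[9,10]cyclodeca[1,2-b]furan-7-yl (2E)-4-[(tert-butyldimethylsilyl)oxy]-2-methylbut-2-enoate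
Product: 24 (1aR,4Z,7R,7aR,10aS,10bS)-1a,5-dimethyl-8-methylidene-9-oxo-1a,2,3,6,7,7a,8,9,10a,10b-decahydrooxireno[9,10]cyclodeca[1,2-b]furan-7-yl (2E)-4-hydroxy-2-methylbut-2-enoate
Conditions: HF·pyridine, pyridine, THF, 0 °C
Reagents that add atoms: none
Why: Fluoride-mediated cleavage of the primary silyl ether (desilylation) under pyridine-buffered conditions leaves the epoxide, the lactone and the ester intact.

**Compound list**
1 | ethynylmagnesium bromide | C#C[Mg]Br | starting material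
2 | methallyl chloride (3-chloro-2-methylprop-1-ene) | C=C(C)CCl | starting material
3 | 2-methylpent-1-en-4-yne | C=C(C)CC#C | intermediate
4 | prenol (3-methylbut-2-en-1-ol) | CC(C)=CCO | starting material
5 | allyl bromide (3-bromoprop-1-ene) | C=CCBr | starting material
6 | dilithiated prenol, lithium (2Z)-4-lithio-3-methylbut-2-en-1-olate | [Li]C/C(C)=C\CO[Li] | intermediate
7 | (2Z)-3-methylhepta-2,6-dien-1-ol | C=CCC/C(C)=C\CO | intermediate
8 | [(2S,3R)-3-(but-3-en-1-yl)-3-methyloxiran-2-yl]methanol | OC[C@@H]1O[C@]1(C)CCC=C | intermediate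
9 | (2R,3R)-3-(but-3-en-1-yl)-3-methyloxirane-2-carbaldehyde | O=C[C@@H]1O[C@]1(C)CCC=C | intermediate
10 | chlorobis(cyclopentadienyl)[(1E)-4-methylpenta-1,4-dien-1-yl]zirconium | C=C(C)C/C=C/[Zr](Cl)(C1C=CC=C1)C1C=CC=C1 | intermediate
11 | methyl[(1E)-4-methylpenta-1,4-dien-1-yl]zinc | C=C(C)C/C=C/[Zn]C | intermediate
12 | (1S,2E)-1-[(2S,3R)-3-(but-3-en-1-yl)-3-methyloxiran-2-yl]-5-methylhexa-2,5-dien-1-ol | C=CCC[C@@]1(C)O[C@H]1[C@@H](O)/C=C/CC(C)=C | intermediate
13 | (S)-[(2S,3R)-3-(but-3-en-1-yl)-3-methyloxiran-2-yl][(2R,3R)-3-(2-methylprop-2-en-1-yl)oxiran-2-yl]methanol | C=CCC[C@@]1(C)O[C@H]1[C@@H](O)[C@H]1O[C@@H]1CC(C)=C | intermediate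
14 | 2-(diethoxyphosphoryl)acetic acid | CCOP(=O)(OCC)CC(=O)O | starting material
15 | (S)-[(2S,3R)-3-(but-3-en-1-yl)-3-methyloxiran-2-yl][(2S,3R)-3-(2-methylprop-2-en-1-yl)oxiran-2-yl]methyl 2-(diethoxyphosphoryl)acetate | C=CCC[C@@]1(C)O[C@H]1[C@@H](OC(=O)CP(=O)(OCC)OCC)[C@H]1O[C@@H]1CC(C)=C | intermediate
16 | diethyl [(4R,5S)-5-[(2S,3R)-3-(but-3-en-1-yl)-3-methyloxiran-2-yl]-4-[(1R)-1-hydroxy-3-methylbut-3-en-1-yl]-2-oxooxolan-3-yl]phosphonate (C3 epimers, formed as the sodium salt) | CCOP(=O)(OCC)C1C(=O)O[C@H]([C@@H]2O[C@]2(C)CCC=C)[C@H]1[C@H](O)CC(C)=C | intermediate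
17 | (4R,5S)-5-[(2S,3R)-3-(but-3-en-1-yl)-3-methyloxiran-2-yl]-4-[(1R)-1-hydroxy-3-methylbut-3-en-1-yl]-3-methylideneoxolan-2-one | C=C1C(=O)O[C@H]([C@@H]2O[C@]2(C)CCC=C)[C@H]1[C@H](O)CC(C)=C | intermediate
18 | 2-[(tert-butyldimethylsilyl)oxy]acetaldehyde | CC(C)(C)[Si](C)(C)OCC=O | starting material
19 | ethyl 2-(triphenyl-λ5-phosphanylidene)propanoate | CCOC(=O)C(C)=P(c1ccccc1)(c1ccccc1)c1ccccc1 | starting material
20 | ethyl (2E)-4-[(tert-butyldimethylsilyl)oxy]-2-methylbut-2-enoate | CCOC(=O)/C(C)=C/CO[Si](C)(C)C(C)(C)C | intermediate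
21 | (2E)-4-[(tert-butyldimethylsilyl)oxy]-2-methylbut-2-enoic acid | OC(=O)/C(C)=C/CO[Si](C)(C)C(C)(C)C | intermediate
22 | (1R)-1-[(2S,3R)-2-[(2S,3R)-3-(but-3-en-1-yl)-3-methyloxiran-2-yl]-4-methylidene-5-oxooxolan-3-yl]-3-methylbut-3-en-1-yl (2E)-4-[(tert-butyldimethylsilyl)oxy]-2-methylbut-2-enoate | C=C1C(=O)O[C@H]([C@@H]2O[C@]2(C)CCC=C)[C@H]1[C@H](OC(=O)/C(C)=C/CO[Si](C)(C)C(C)(C)C)CC(C)=C | intermediate
23 | (1aR,4Z,7R,7aR,10aS,10bS)-1a,5-dimethyl-8-methylidene-9-oxo-1a,2,3,6,7,7a,8,9,10a,10b-decahydrooxireno[9,10]cyclodeca[1,2-b]furan-7-yl (2E)-4-[(tert-butyldimethylsilyl)oxy]-2-methylbut-2-enoate | C=C1C(=O)O[C@H]2[C@H]1[C@H](OC(=O)/C(C)=C/CO[Si](C)(C)C(C)(C)C)C/C(C)=C\CC[C@@]1(C)O[C@@H]21 | intermediate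
24 | (1aR,4Z,7R,7aR,10aS,10bS)-1a,5-dimethyl-8-methylidene-9-oxo-1a,2,3,6,7,7a,8,9,10a,10b-decahydrooxireno[9,10]cyclodeca[1,2-b]furan-7-yl (2E)-4-hydroxy-2-methylbut-2-enoate (CNP0198076.6) | C=C1C(=O)O[C@H]2[C@H]1[C@H](OC(=O)/C(C)=C/CO)C/C(C)=C\CC[C@@]1(C)O[C@@H]21 | target

**Step count and risks**

Total steps: 13. Longest linear sequence: 10 (steps 2–8 and 11–13).

The three steps most likely to fail:

Step 5 (facial selectivity of the alkenylzinc addition to the epoxy aldehyde). The matched Sharpless step 6 already leaves the wrong C6 epimer largely unreacted, but if the ratio is poor the fallback sets out from 9 and 3 and comes back at 12. The addition is run without regard to selectivity, giving 12 together with its carbinol epimer (1R,2E)-1-[(2S,3R)-3-(but-3-en-1-yl)-3-methyloxiran-2-yl]-5-methylhexa-2,5-dien-1-ol F1. The mixture is oxidised with Dess–Martin periodinane (CH2Cl2, 0 °C) to the epoxy dienone (2E)-1-[(2R,3R)-3-(but-3-en-1-yl)-3-methyloxiran-2-yl]-5-methylhexa-2,5-dien-1-one F2. F2 is reduced with Zn(BH4)2 in Et2O at −40 °C; zinc chelation between the ketone and oxirane oxygens is known to give the anti (erythro) epoxy alcohol, so a single epimer 12 is returned.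

Step 8 (the proposed new cyclisation; risks are attack at C5 of the other oxirane, 6-endo opening, and sluggish reaction of the stabilised carbanion). The fallback uses known reaction types, sets out from 12 and comes back at 22, bypassing steps 6, 7, 8 and 11.
- 12 is esterified with 14 (DCC, DMAP) to (1S,2E)-1-[(2S,3R)-3-(but-3-en-1-yl)-3-methyloxiran-2-yl]-5-methylhexa-2,5-dien-1-yl 2-(diethoxyphosphoryl)acetate F3.
- Regitz diazo transfer (4-acetamidobenzenesulfonyl azide, DBU, MeCN) gives (1S,2E)-1-[(2S,3R)-3-(but-3-en-1-yl)-3-methyloxiran-2-yl]-5-methylhexa-2,5-dien-1-yl 2-diazo-2-(diethoxyphosphoryl)acetate F4.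
- Rh2(OAc)4 (dirhodium tetraacetate, 1 mol%, CH2Cl2, 40 °C) effects intramolecular cyclopropanation of the E olefin on the face that keeps the oxiranyl group exo, giving diethyl [(1S,4S,5R,6S)-4-[(2S,3R)-3-(but-3-en-1-yl)-3-methyloxiran-2-yl]-6-(2-methylprop-2-en-1-yl)-2-oxo-3-oxabicyclo[3.1.0]hexan-1-yl]phosphonate F5.
- Homoconjugate opening of this doubly activated cyclopropane at C8 by acid 21 with Cs2CO3 (DMF, 60 °C, inversion) installs the side chain and gives (1R)-1-[(2S,3R)-4-(diethoxyphosphoryl)-2-[(2S,3R)-3-(but-3-en-1-yl)-3-methyloxiran-2-yl]-5-oxooxolan-3-yl]-3-methylbut-3-en-1-yl (2E)-4-[(tert-butyldimethylsilyl)oxy]-2-methylbut-2-enoate F6.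
- NaH and (CH2O)n in THF then give 22 by Horner–Wadsworth–Emmons methylenation.

Step 12 (closing a ten-membered ring onto a 1,1-disubstituted olefin; risks are low conversion, oligomers, or E/Z mixtures). The fallback moves ring closure in front of the acylation, sets out from 17 and comes back at 23. Hydroxy lactone 17, which lacks the bulky ester next to the methallyl unit and carries a free homoallylic hydroxyl, is cyclised with the second-generation Hoveyda–Grubbs catalyst (toluene, 1 mM, 100 °C) to (1aR,4Z,7R,7aR,10aS,10bS)-7-hydroxy-1a,5-dimethyl-8-methylidene-2,3,6,7,7a,8,10a,10b-octahydrooxireno[9,10]cyclodeca[1,2-b]furan-9(1aH)-one F7. F7 is then esterified with 21 (DCC, DMAP) to give 23.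

**Further compounds**
F1 | step 5 | (1R,2E)-1-[(2S,3R)-3-(but-3-en-1-yl)-3-methyloxiran-2-yl]-5-methylhexa-2,5-dien-1-ol | C=CCC[C@@]1(C)O[C@H]1[C@H](O)/C=C/CC(C)=C
F2 | step 5 | (2E)-1-[(2R,3R)-3-(but-3-en-1-yl)-3-methyloxiran-2-yl]-5-methylhexa-2,5-dien-1-one | C=CCC[C@@]1(C)O[C@H]1C(=O)/C=C/CC(C)=C
F3 | step 8 | (1S,2E)-1-[(2S,3R)-3-(but-3-en-1-yl)-3-methyloxiran-2-yl]-5-methylhexa-2,5-dien-1-yl 2-(diethoxyphosphoryl)acetate | C=CCC[C@@]1(C)O[C@H]1[C@@H](OC(=O)CP(=O)(OCC)OCC)/C=C/CC(C)=C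
F4 | step 8 | (1S,2E)-1-[(2S,3R)-3-(but-3-en-1-yl)-3-methyloxiran-2-yl]-5-methylhexa-2,5-dien-1-yl 2-diazo-2-(diethoxyphosphoryl)acetate | C=CCC[C@@]1(C)O[C@H]1[C@@H](OC(=O)C(=[N+]=[N-])P(=O)(OCC)OCC)/C=C/CC(C)=C
F5 | step 8 | diethyl [(1S,4S,5R,6S)-4-[(2S,3R)-3-(but-3-en-1-yl)-3-methyloxiran-2-yl]-6-(2-methylprop-2-en-1-yl)-2-oxo-3-oxabicyclo[3.1.0]hexan-1-yl]phosphonate | CCOP(=O)(OCC)[C@]12C(=O)O[C@H]([C@@H]3O[C@]3(C)CCC=C)[C@H]1[C@@H]2CC(C)=C
F6 | step 8 | (1R)-1-[(2S,3R)-4-(diethoxyphosphoryl)-2-[(2S,3R)-3-(but-3-en-1-yl)-3-methyloxiran-2-yl]-5-oxooxolan-3-yl]-3-methylbut-3-en-1-yl (2E)-4-[(tert-butyldimethylsilyl)oxy]-2-methylbut-2-enoate | CCOP(=O)(OCC)C1C(=O)O[C@H]([C@@H]2O[C@]2(C)CCC=C)[C@H]1[C@H](OC(=O)/C(C)=C/CO[Si](C)(C)C(C)(C)C)CC(C)=C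
F7 | step 12 | (1aR,4Z,7R,7aR,10aS,10bS)-7-hydroxy-1a,5-dimethyl-8-methylidene-2,3,6,7,7a,8,10a,10b-octahydrooxireno[9,10]cyclodeca[1,2-b]furan-9(1aH)-one | C=C1C(=O)O[C@H]2[C@H]1[C@H](O)C/C(C)=C\CC[C@@]1(C)O[C@@H]21
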